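## Retrosynthetic overview

1. The last step closes ring B and the spiro centre: the acyclic tail bromochloride of monocyclic acetate 17 is ionised in HFIP to an enantiopure bromonium ion, the exocyclic tetrasubstituted alkene attacks it (C6–C7 bond), and the C1 acetate traps the C11 cation. This replaces the usual Diels–Alder spiroannulation.
2. The ring A halogens go in before spirocyclisation, by hydroxyl-directed bromochlorination of cyclohexenol 13, while the future nucleophilic alkene is masked as an electron-poor enol triflate (later OTf → CH3 by Negishi coupling).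
3. Ring A comes from ring-closing metathesis; C1 is set by asymmetric methallylation of an enal.
4. The alkene geometry comes from an (E)-enol triflate of a β-keto ester, itself made by dianion alkylation with the triflate of (R)-2-bromo-3-chloro-3-methylbutanol (enantioselective bromochlorination of prenol).
5. Order of ring formation: ring A (step 8), then ring B (step 12).

The enantiomer of the tridentate Schiff-base ligand (a salicylaldimine of a chiral cis-1,2-amino alcohol) that gives (R)-3 is fixed in a first screen.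
Numbering in names and text follows the target: C1 = C–O carbon, C3 = C(CH3)Cl, C4 = CHBr, C6 = spiro carbon, C7 = C(CH3)2, C8 = CHBr of ring B, C11 = C(CH3)OH.

## Route

Step 1
Reactants: 1 3-methylbut-2-en-1-ol (prenol)
Product: 3 (2R)-2-bromo-3-chloro-3-methylbutan-1-ol, via chlorotitanium alkoxide 2 (not isolated)
Conditions: NBS (1.1 equiv), ClTi(OiPr)3 (1.1 equiv), chiral Schiff-base ligand (20 mol %, the enantiomer that gives (R)-3), hexanes, −20 °C; aq. work-up
Reagents that add atoms: N-bromosuccinimide, O=C1CCC(=O)N1Br; chlorotitanium triisopropoxide, CC(C)O[Ti](Cl)(OC(C)C)OC(C)C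
Why: Catalytic enantioselective bromochlorination of an allylic alcohol, in which the ligand-bound titanium alkoxide delivers chloride to the tertiary (Markovnikov) carbon anti to bromine and the chiral ligand fixes the CHBr centre as R.

Step 2
Reactants: 3 (2R)-2-bromo-3-chloro-3-methylbutan-1-ol
Product: 4 (2R)-2-bromo-3-chloro-3-methylbutyl trifluoromethanesulfonate
Conditions: Tf2O (1.1 equiv), 2,6-lutidine (1.3 equiv), CH2Cl2, −78 °C; used crude
Reagents that add atoms: triflic anhydride, O=S(=O)(OS(=O)(=O)C(F)(F)F)C(F)(F)F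
Why: O-Triflation of the primary alcohol at low temperature with a hindered base gives the alkylating agent without touching the CHBr stereocentre.

Step 3
Reactants: 5 ethyl 2-acetylpent-4-enoate (ethyl 2-allylacetoacetate); 4 (2R)-2-bromo-3-chloro-3-methylbutyl trifluoromethanesulfonate
Product: 7 ethyl (6R)-6-bromo-7-chloro-7-methyl-3-oxo-2-(prop-2-en-1-yl)octanoate, via sodium lithium dianion 6 (not isolated)
Conditions: 5, NaH (1.1 equiv), THF, 0 °C; n-BuLi (1.05 equiv), 0 °C; then 4, −78 → −40 °C; aq. work-up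
Reagents that add atoms: none
Why: γ-Alkylation of a β-keto ester dianion, in which the terminal carbanion displaces the primary triflate (SN2) at low temperature and the R centre is carried over unchanged.

Step 4
Reactants: 7 ethyl (6R)-6-bromo-7-chloro-7-methyl-3-oxo-2-(prop-2-en-1-yl)octanoate
Product: 8 ethyl (2E,6R)-6-bromo-7-chloro-7-methyl-2-(prop-2-en-1-yl)-3-{[(trifluoromethyl)sulfonyl]oxy}oct-2-enoate
Conditions: Tf2O (1.5 equiv), 25% aq. Me4NOH (3 equiv), toluene, 0 °C, 15 min
Reagents that add atoms: triflic anhydride, O=S(=O)(OS(=O)(=O)C(F)(F)F)C(F)(F)F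
Why: Stereoselective enol triflation of a β-keto ester, in which the non-chelated ammonium enolate reacts with its oxygen anti to the ester (no metal chelate, least alkyl/alkyl strain), placing OTf trans to CO2Et and the tail CH2 cis to it, the geometry later needed for C10 cis to C1.

Step 5
Reactants: 8 the (E)-enol triflate ester
Product: 9 (2E,6R)-6-bromo-7-chloro-1-hydroxy-7-methyl-2-(prop-2-en-1-yl)oct-2-en-3-yl trifluoromethanesulfonate
Conditions: i-Bu2AlH (2.3 equiv), CH2Cl2, −78 °C; aq. potassium sodium tartrate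
Reagents that add atoms: none
Why: 1,2-Reduction of the enoate with DIBAL-H stops at the allylic alcohol and leaves the vinyl triflate, the alkene geometry and the alkyl halides intact.

Step 6
Reactants: 9 the allylic alcohol
Product: 10 (2E,6R)-6-bromo-7-chloro-7-methyl-1-oxo-2-(prop-2-en-1-yl)oct-2-en-3-yl trifluoromethanesulfonate
Conditions: Dess–Martin periodinane (1.2 equiv), CH2Cl2, 0 °C, 30 min; used at once
Reagents that add atoms: none
Why: Dess–Martin oxidation of the allylic alcohol under neutral conditions gives the β-triflyloxy enal without E/Z isomerisation.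

Step 7
Reactants: 10 the β-triflyloxy enal
Product: 12 (4R,5E,9R)-9-bromo-10-chloro-4-hydroxy-2,10-dimethyl-5-(prop-2-en-1-yl)undeca-1,5-dien-6-yl trifluoromethanesulfonate, via diisopinocampheylborinate 11 (not isolated)
Conditions: (+)-Ipc2BCl [from (−)-α-pinene], CH2=C(CH3)CH2MgCl, Et2O, −78 → 0 °C; then 10, −78 °C; HOCH2CH2NH2 work-up
Reagents that add atoms: 2-methylallylmagnesium chloride, CC(=C)C[Mg]Cl
Why: Asymmetric methallylboration (Brown type), in which the closed chair transition state of the (−)-α-pinene-derived borane adds to the Re face of the aldehyde and sets C1 as R under reagent control, while 1,2-addition spares the vinyl triflate.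

Step 8
Reactants: 12 the dienyl alcohol
Product: 13 (1R,6E)-6-[(4R)-4-bromo-5-chloro-5-methyl-1-{[(trifluoromethyl)sulfonyl]oxy}hexylidene]-3-methylcyclohex-3-en-1-ol
Conditions: second-generation Grubbs catalyst RuCl2(=CHPh)(PCy3)(H2IMes) (5 mol %), CH2Cl2 (5 mM), 40 °C
Reagents that add atoms: none
Why: Ring-closing metathesis between the methallyl and allyl alkenes closes ring A as the trisubstituted cyclohexene with loss of ethene, while the fully substituted, electron-poor enol triflate alkene does not react.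

Step 9
Reactants: 13 the ring A cyclohexenol
Product: 15 (1R,3S,4S,6E)-4-bromo-6-[(4R)-4-bromo-5-chloro-5-methyl-1-{[(trifluoromethyl)sulfonyl]oxy}hexylidene]-3-chloro-3-methylcyclohexan-1-ol, via chlorotitanium alkoxide 14 (not isolated)
Conditions: ClTi(OiPr)3 (1.3 equiv), CH2Cl2–hexanes, −20 °C, 30 min; NBS (1.1 equiv), −20 → 0 °C; aq. work-up
Reagents that add atoms: N-bromosuccinimide, O=C1CCC(=O)N1Br; chlorotitanium triisopropoxide, CC(C)O[Ti](Cl)(OC(C)C)OC(C)C
Why: Proposed new method: the titanium alkoxide of the pseudoaxial C1 hydroxyl (axial because of allylic 1,3-strain with the cis CH2 of the exocyclic alkene) delivers chloride through a six-membered array to the tertiary C3 on its own face while bromine adds to the opposite face (anti, Markovnikov), giving Cl cis to C1–O and Br trans to Cl, and the enol triflate alkene is too electron-poor to react with NBS; the closest known reaction is the titanium-mediated bromochlorination of allylic alcohols with intramolecular chloride delivery, extended here to a homoallylic alcohol.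

Step 10
Reactants: 15 the bromochloro alcohol
Product: 16 (1R,3S,4S,6E)-4-bromo-6-[(4R)-4-bromo-5-chloro-5-methyl-1-{[(trifluoromethyl)sulfonyl]oxy}hexylidene]-3-chloro-3-methylcyclohexyl acetate
Conditions: Ac2O, pyridine, DMAP (cat.), CH2Cl2, 0 °C → rt
Reagents that add atoms: acetic anhydride, CC(=O)OC(C)=O
Why: DMAP-catalysed acylation installs the acetate of the target, which also prevents alkoxide-triggered fragmentation of the neighbouring vinyl triflate in the next step.

Step 11
Reactants: 16 the vinyl triflate acetate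
Product: 17 (1R,3S,4S,6Z)-4-bromo-6-[(5R)-5-bromo-6-chloro-6-methylheptan-2-ylidene]-3-chloro-3-methylcyclohexyl acetate
Conditions: MeZnCl (3 equiv), Pd(PPh3)4 (5 mol %), THF, 45 °C
Reagents that add atoms: methylzinc chloride, C[Zn]Cl
Why: Negishi cross-coupling, in which zerovalent palladium inserts into the vinyl C–OTf bond and methyl is transferred with retention of geometry, unmasking the nucleophilic tetrasubstituted alkene with CH3 cis to C5 and the tail cis to C1, while the unactivated secondary bromides and tertiary chlorides do not undergo oxidative addition.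

Step 12
Reactants: 17 the monocyclic acetate
Product: 20 (1R,3S,4S,6R,8R,11R)-4,8-dibromo-3-chloro-11-hydroxy-3,7,7,11-tetramethylspiro[5.5]undecan-1-yl acetate (CNP0170512.2), via bromonium ion 18 (not isolated), via dioxanylium ion 19 (not isolated)
Conditions: (CF3)2CHOH (HFIP), H2O (5 equiv), NaHCO3 (3 equiv), 0 °C → rt
Reagents that add atoms: water, O
Why: Proposed new method: in HFIP the acyclic tertiary chloride ionises with anchimeric help of the vicinal bromine to an enantiopure bromonium ion (C8 stays R), the tetrasubstituted alkene attacks the C(CH3)2 terminus through a chair transition state with bromine equatorial (C6 set as R), the acetate carbonyl closes onto the C11 cation anti to the new C6–C7 bond (C11 set as R), and water opens the dioxanylium ion to the secondary acetate and tertiary alcohol; the closest known reactions are the solvolytic bromopolyene cyclisation of vicinal bromochlorides in HFIP and acyloxy neighbouring-group termination of cation–olefin cyclisations.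

## Compound list

1 | 3-methylbut-2-en-1-ol (prenol) | CC(C)=CCO | starting material
2 | chlorodiisopropoxytitanium 3-methylbut-2-en-1-olate (not isolated) | CC(C)=CCO[Ti](Cl)(OC(C)C)OC(C)C | intermediate
3 | (2R)-2-bromo-3-chloro-3-methylbutan-1-ol | OC[C@@H](Br)C(C)(C)Cl | intermediate
4 | (2R)-2-bromo-3-chloro-3-methylbutyl trifluoromethanesulfonate | FC(F)(F)S(=O)(=O)OC[C@@H](Br)C(C)(C)Cl | intermediate
5 | ethyl 2-acetylpent-4-enoate (ethyl 2-allylacetoacetate) | CCOC(=O)C(CC=C)C(C)=O | starting material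
6 | sodium lithium dianion of 5 (not isolated) | [Na+].[Li+].CCOC(=O)[C-](CC=C)C(=O)[CH2-] | intermediate
7 | ethyl (6R)-6-bromo-7-chloro-7-methyl-3-oxo-2-(prop-2-en-1-yl)octanoate (C2 epimers) | CCOC(=O)C(CC=C)C(=O)CC[C@@H](Br)C(C)(C)Cl | intermediate
8 | ethyl (2E,6R)-6-bromo-7-chloro-7-methyl-2-(prop-2-en-1-yl)-3-{[(trifluoromethyl)sulfonyl]oxy}oct-2-enoate | CCOC(=O)/C(CC=C)=C(/OS(=O)(=O)C(F)(F)F)CC[C@@H](Br)C(C)(C)Cl | intermediate
9 | (2E,6R)-6-bromo-7-chloro-1-hydroxy-7-methyl-2-(prop-2-en-1-yl)oct-2-en-3-yl trifluoromethanesulfonate | OC/C(CC=C)=C(/OS(=O)(=O)C(F)(F)F)CC[C@@H](Br)C(C)(C)Cl | intermediate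
10 | (2E,6R)-6-bromo-7-chloro-7-methyl-1-oxo-2-(prop-2-en-1-yl)oct-2-en-3-yl trifluoromethanesulfonate | O=C/C(CC=C)=C(/OS(=O)(=O)C(F)(F)F)CC[C@@H](Br)C(C)(C)Cl | intermediate
11 | diisopinocampheylborinate ester of 12 (not isolated) | CC(=C)C[C@@H](OB([C@H]1C[C@H]2C[C@@H]([C@@H]1C)C2(C)C)[C@H]1C[C@H]2C[C@@H]([C@@H]1C)C2(C)C)/C(CC=C)=C(/OS(=O)(=O)C(F)(F)F)CC[C@@H](Br)C(C)(C)Cl | intermediate
12 | (4R,5E,9R)-9-bromo-10-chloro-4-hydroxy-2,10-dimethyl-5-(prop-2-en-1-yl)undeca-1,5-dien-6-yl trifluoromethanesulfonate | CC(=C)C[C@@H](O)/C(CC=C)=C(/OS(=O)(=O)C(F)(F)F)CC[C@@H](Br)C(C)(C)Cl | intermediate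
13 | (1R,6E)-6-[(4R)-4-bromo-5-chloro-5-methyl-1-{[(trifluoromethyl)sulfonyl]oxy}hexylidene]-3-methylcyclohex-3-en-1-ol | CC1=CC/C(=C(\OS(=O)(=O)C(F)(F)F)CC[C@@H](Br)C(C)(C)Cl)[C@H](O)C1 | intermediate
14 | chlorodiisopropoxytitanium alkoxide of 13 (not isolated) | CC1=CC/C(=C(\OS(=O)(=O)C(F)(F)F)CC[C@@H](Br)C(C)(C)Cl)[C@H](O[Ti](Cl)(OC(C)C)OC(C)C)C1 | intermediate
15 | (1R,3S,4S,6E)-4-bromo-6-[(4R)-4-bromo-5-chloro-5-methyl-1-{[(trifluoromethyl)sulfonyl]oxy}hexylidene]-3-chloro-3-methylcyclohexan-1-ol | O[C@@H]1C[C@](C)(Cl)[C@@H](Br)C/C1=C(\OS(=O)(=O)C(F)(F)F)CC[C@@H](Br)C(C)(C)Cl | intermediate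
16 | (1R,3S,4S,6E)-4-bromo-6-[(4R)-4-bromo-5-chloro-5-methyl-1-{[(trifluoromethyl)sulfonyl]oxy}hexylidene]-3-chloro-3-methylcyclohexyl acetate | CC(=O)O[C@@H]1C[C@](C)(Cl)[C@@H](Br)C/C1=C(\OS(=O)(=O)C(F)(F)F)CC[C@@H](Br)C(C)(C)Cl | intermediate
17 | (1R,3S,4S,6Z)-4-bromo-6-[(5R)-5-bromo-6-chloro-6-methylheptan-2-ylidene]-3-chloro-3-methylcyclohexyl acetate | CC(=O)O[C@@H]1C[C@](C)(Cl)[C@@H](Br)C/C1=C(\C)CC[C@@H](Br)C(C)(C)Cl | intermediate
18 | C7–C8 bromonium (bromiranium) ion of 17 (not isolated) | CC(=O)O[C@@H]1C[C@](C)(Cl)[C@@H](Br)C/C1=C(\C)CC[C@@H]2C(C)(C)[Br+]2 | intermediate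
19 | 2-methyl-1,3-dioxan-2-ylium ion bridging C1–O and C11–O of the spirocycle (not isolated) | C[C+]1O[C@@H]2C[C@](C)(Cl)[C@@H](Br)C[C@@]23C(C)(C)[C@H](Br)CC[C@@]3(C)O1 | intermediate
20 | (1R,3S,4S,6R,8R,11R)-4,8-dibromo-3-chloro-11-hydroxy-3,7,7,11-tetramethylspiro[5.5]undecan-1-yl acetate | CC(=O)O[C@@H]1C[C@](C)(Cl)[C@@H](Br)C[C@@]12C(C)(C)[C@H](Br)CC[C@@]2(C)O | target

## Step count and risks

Total steps: 12. Longest linear sequence: 12 steps (1 → 20); 5 is commercial and enters in step 3.

The three steps most likely to fail: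

Step 12 (spirocyclisation cascade). Three things can go wrong. The ring A tertiary chloride can ionise competitively, helped by its anti bromine and trapped by the cis-1,3 acetate or by water; it should be slower than the tail because of the acetoxy group and because the diequatorial chair is unreactive. The C11 cation can lose a proton instead of being trapped. The dioxanylium ion 19 can open to the tertiary acetate. The fallback changes the terminating group and removes water from the medium. It sets out from 15. Boc2O and DMAP in MeCN give (1R,3S,4S,6E)-4-bromo-6-[(4R)-4-bromo-5-chloro-5-methyl-1-{[(trifluoromethyl)sulfonyl]oxy}hexylidene]-3-chloro-3-methylcyclohexyl tert-butyl carbonate F6. Negishi methylation (MeZnCl, Pd(PPh3)4, THF) gives (1R,3S,4S,6Z)-4-bromo-6-[(5R)-5-bromo-6-chloro-6-methylheptan-2-ylidene]-3-chloro-3-methylcyclohexyl tert-butyl carbonate F7. Anhydrous HFIP with NaHCO3 then gives, by the same bromonium cyclisation with irreversible carbonate capture and loss of isobutene, (1R,3S,4S,6R,8R,11R)-4,8-dibromo-3-chloro-3,7,7,11-tetramethylspiro[5.5]undecane-1,11-diyl carbonate F8. Methanolysis (K2CO3 cat., MeOH, rt) gives (1R,3S,4S,6R,8R,11R)-4,8-dibromo-3-chloro-3,7,7,11-tetramethylspiro[5.5]undecane-1,11-diol F9. Selective acetylation of the secondary hydroxyl (Ac2O, pyridine, DMAP) comes back to the route at 20.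

Step 9 (directed bromochlorination). The titanium-bound oxygen may attack C4 across the ring (bromoetherification to a 7-oxabicyclo[2.2.1]heptane) instead of delivering chloride to C3, or delivery from a homoallylic position may be inefficient. The fallback replaces alkene dihalogenation by an epoxide route and sets out from 13. Hydroxyl-directed epoxidation (VO(acac)2 cat., t-BuOOH, CH2Cl2, 0 °C) on the face of the C1 hydroxyl gives (1R,3S,4R,6E)-6-[(4R)-4-bromo-5-chloro-5-methyl-1-{[(trifluoromethyl)sulfonyl]oxy}hexylidene]-3,4-epoxy-3-methylcyclohexan-1-ol F4. Bromide opening at the secondary C4 with inversion (Li2NiBr4, THF, 0 °C) gives (1R,3S,4S,6E)-4-bromo-6-[(4R)-4-bromo-5-chloro-5-methyl-1-{[(trifluoromethyl)sulfonyl]oxy}hexylidene]-3-methylcyclohexane-1,3-diol F5. Treatment with HCl in CH2Cl2 converts the tertiary hydroxyl into chloride with retention through the bromonium ion (double inversion) and comes back to the route at 15.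

Step 3 (dianion alkylation). The basic dianion may attack bromine or abstract the CHBr proton of the hindered β-bromo triflate and cause elimination instead of SN2. The fallback uses a soft organocopper nucleophile and builds the keto ester by aldol and oxidation; it sets out from 4. Allylmagnesium bromide with CuI (10 mol %) in THF at −78 °C gives (5R)-5-bromo-6-chloro-6-methylhept-1-ene F1. Ozonolysis (O3, CH2Cl2, −78 °C; PPh3) gives (4R)-4-bromo-5-chloro-5-methylhexanal F2. Aldol addition of the lithium enolate of ethyl pent-4-enoate (LiN(iPr)2, THF, −78 °C) gives ethyl (6R)-6-bromo-7-chloro-3-hydroxy-7-methyl-2-(prop-2-en-1-yl)octanoate F3. Dess–Martin oxidation comes back to the route at 7.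

Further compounds

F1 | step 3 | (5R)-5-bromo-6-chloro-6-methylhept-1-ene | C=CCC[C@@H](Br)C(C)(C)Cl
F2 | step 3 | (4R)-4-bromo-5-chloro-5-methylhexanal | O=CCC[C@@H](Br)C(C)(C)Cl
F3 | step 3 | ethyl (6R)-6-bromo-7-chloro-3-hydroxy-7-methyl-2-(prop-2-en-1-yl)octanoate | CCOC(=O)C(CC=C)C(O)CC[C@@H](Br)C(C)(C)Cl
F4 | step 9 | (1R,3S,4R,6E)-6-[(4R)-4-bromo-5-chloro-5-methyl-1-{[(trifluoromethyl)sulfonyl]oxy}hexylidene]-3,4-epoxy-3-methylcyclohexan-1-ol | O[C@@H]1C[C@]2(C)O[C@@H]2C/C1=C(\OS(=O)(=O)C(F)(F)F)CC[C@@H](Br)C(C)(C)Cl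
F5 | step 9 | (1R,3S,4S,6E)-4-bromo-6-[(4R)-4-bromo-5-chloro-5-methyl-1-{[(trifluoromethyl)sulfonyl]oxy}hexylidene]-3-methylcyclohexane-1,3-diol | O[C@@H]1C[C@](C)(O)[C@@H](Br)C/C1=C(\OS(=O)(=O)C(F)(F)F)CC[C@@H](Br)C(C)(C)Cl
F6 | step 12 | (1R,3S,4S,6E)-4-bromo-6-[(4R)-4-bromo-5-chloro-5-methyl-1-{[(trifluoromethyl)sulfonyl]oxy}hexylidene]-3-chloro-3-methylcyclohexyl tert-butyl carbonate | CC(C)(C)OC(=O)O[C@@H]1C[C@](C)(Cl)[C@@H](Br)C/C1=C(\OS(=O)(=O)C(F)(F)F)CC[C@@H](Br)C(C)(C)Cl
F7 | step 12 | (1R,3S,4S,6Z)-4-bromo-6-[(5R)-5-bromo-6-chloro-6-methylheptan-2-ylidene]-3-chloro-3-methylcyclohexyl tert-butyl carbonate | CC(C)(C)OC(=O)O[C@@H]1C[C@](C)(Cl)[C@@H](Br)C/C1=C(\C)CC[C@@H](Br)C(C)(C)Cl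
F8 | step 12 | (1R,3S,4S,6R,8R,11R)-4,8-dibromo-3-chloro-3,7,7,11-tetramethylspiro[5.5]undecane-1,11-diyl carbonate | O=C1O[C@@H]2C[C@](C)(Cl)[C@@H](Br)C[C@@]23C(C)(C)[C@H](Br)CC[C@@]3(C)O1
F9 | step 12 | (1R,3S,4S,6R,8R,11R)-4,8-dibromo-3-chloro-3,7,7,11-tetramethylspiro[5.5]undecane-1,11-diol | O[C@@H]1C[C@](C)(Cl)[C@@H](Br)C[C@@]12C(C)(C)[C@H](Br)CC[C@@]2(C)O
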